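**Retrosynthetic overview**
1. Numbering used here (decalin positions): C3 = carbon bearing the aryl ether and a methyl, C10 = angular methyl carbon, C5 = ring-fusion CH, C7 = carbon bearing the 2-hydroxypropan-2-yl group; ring A = C1–C5 + C10, ring B = C5–C10.
2. Late disconnections: aryl–allyl bond (Suzuki at C–Cl), biaryl bond (Suzuki at C–Br), side-chain alcohol (Mukaiyama hydration of an isopropenyl group), C3–O–aryl bond (arylation of the tertiary alkoxide with a diaryliodonium salt), leading back to decalinol 15.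
3. Enabling feature: in ring A the oxygenated C3 is 1,3 to C1, and C1 is bonded to the quaternary C10 that carries the C5–C10 bond. A temporary carbonyl at C1 therefore makes C2–C3 an aldol bond and C5–C10 the Michael bond of a C1/C3 1,5-diketone.
4. Key disconnection: both bonds are cut at once, giving the acyclic enone-ketone 9 with C7 as its only controlling stereocentre. Ring B closes first (Michael), ring A second (aldol), setting C5, C10 and C3; the C1 carbonyl is then removed via the tosylhydrazone.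
5. 9 comes from (R)-limonene: cleavage of the ring C=C keeps C7 and leaves the isopropenyl group as a masked tertiary alcohol; the ketone end is homologated (TosMIC, MeLi) and the aldehyde end extended by Wittig olefination. Both arene rings are bought.

Key step: step 5

Assumption: 2-allyl-4-bromophenol (24) and 2-bromo-4-chloro-1-iodobenzene (16) are taken as purchasable; the (R) centre of limonene maps onto C7 of the target with the same descriptor.

Step 1
Reactants: 1 (R)-(+)-limonene
Product: 4 (5R)-7,7-dimethoxy-5-(prop-1-en-2-yl)heptan-2-one, via methoxy-hydroperoxide aldehyde 2 (not isolated), via hydroperoxy acetal 3 (not isolated)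
Conditions: O3 (1.0 equiv), CH2Cl2/MeOH, −78 °C; TsOH·H2O (cat.), rt; NaHCO3, Me2S, rt
Reagents that add atoms: ozone [O-][O+]=O; methanol CO
Why: Unsymmetrical ozonolysis with in-situ acetal formation: ozone should attack the trisubstituted ring alkene faster than the isopropenyl group, methanol traps the carbonyl oxide at the methyl-bearing carbon, the aldehyde end is acetalised and Me2S reduces the hydroperoxide to the ketone; the future C7 centre is untouched.

Step 2
Reactants: 4 (5R)-7,7-dimethoxy-5-(prop-1-en-2-yl)heptan-2-one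
Product: 5 (5R)-7,7-dimethoxy-2-methyl-5-(prop-1-en-2-yl)heptanenitrile (C2 epimers)
Conditions: TosMIC, KOt-Bu, EtOH (2 equiv), DME, 0 °C to 40 °C
Reagents that add atoms: TosMIC (p-toluenesulfonylmethyl isocyanide) Cc1ccc(cc1)S(=O)(=O)C[N+]#[C-]
Why: van Leusen reductive cyanation turns the methyl ketone into the homologous secondary nitrile without touching acetal or alkene; the new centre forms as both epimers, which does not matter because it becomes the enolate carbon C10 in step 5.

Step 3
Reactants: 5 (5R)-7,7-dimethoxy-2-methyl-5-(prop-1-en-2-yl)heptanenitrile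
Product: 8 (3R)-6-methyl-7-oxo-3-(prop-1-en-2-yl)octanal (C6 epimers), via lithium ketimide 6 (not isolated), via keto acetal 7 (not isolated)
Conditions: MeLi, Et2O, −78 °C to 0 °C; then 1 M HCl, THF, 0 °C to rt
Reagents that add atoms: methyllithium [Li]C; water O
Why: Organolithium addition to a nitrile stops at the N-lithio ketimine, and the aqueous acid work-up hydrolyses first the ketimine and then the dimethyl acetal, giving the methyl ketone and the aldehyde; no stereocentre of consequence is formed.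

Step 4
Reactants: 8 (3R)-6-methyl-7-oxo-3-(prop-1-en-2-yl)octanal
Product: 9 (3E,6R)-9-methyl-6-(prop-1-en-2-yl)undec-3-ene-2,10-dione (C9 epimers)
Conditions: Ph3P=CHC(O)CH3, CH2Cl2, rt
Reagents that add atoms: 1-(triphenylphosphoranylidene)propan-2-one CC(=O)C=P(c1ccccc1)(c1ccccc1)c1ccccc1
Why: Wittig olefination with the stabilised acetonyl ylide should react only at the aldehyde, not at the α-branched ketone, and give the (E)-enone.

Step 5
Reactants: 9 (3E,6R)-9-methyl-6-(prop-1-en-2-yl)undec-3-ene-2,10-dione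
Product: 11 (3S,4aS,6R,8aR)-3-hydroxy-3,8a-dimethyl-6-(prop-1-en-2-yl)octahydronaphthalen-1(2H)-one, via Michael adduct diketone 10 (not isolated)
Conditions: KOt-Bu (0.2 equiv), t-BuOH/THF (0.02 M), 0 °C to rt; aq. NH4Cl
Reagents that add atoms: none
Why: Catalytic tert-butoxide equilibrates the ketone enolates of 9; only the more substituted enolate (C10) can reach the enone through a six-membered transition state, so a 6-(enolexo)-exo-trig Michael addition closes ring B (C5–C10), and the methyl-ketone enolate (C2) of the resulting 1,5-diketone 10 then closes ring A by a 6-(enolendo)-exo-trig aldol addition to the C3 ketone (C2–C3). The closest known reaction type is the internal Michael–aldol bicyclisation of acyclic keto-enones used to build trans-hydrindanes. C5 is set by a chair transition state in which the C7 isopropenyl group and the (E)-enone arm are both equatorial (1,3-cis). C10 is set in the same transition state: the small methyl should take the crowded axial site and the solvated oxyvinyl unit the equatorial one, placing the acetyl and 2-oxopropyl arms trans-diequatorial (trans-decalin), and since the Michael step is reversible, a cis-disposed adduct, whose aldol closure suffers a 1,3-diaxial clash, can revert and funnel to the trans ketol. C3 is set in the aldol chair with methyl equatorial and the alkoxide axial (potassium bridging the enolate and carbonyl oxygens), which is also the more stable ketol. The step needs the aldol to run from C2 onto C3 rather than from the other methyl onto C1, which the quaternary C10 next to C1 secures, and it must stop before dehydration, hence substoichiometric base at low temperature.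

Step 6
Reactants: 11 (3S,4aS,6R,8aR)-3-hydroxy-3,8a-dimethyl-6-(prop-1-en-2-yl)octahydronaphthalen-1(2H)-one
Product: 12 tosylhydrazone of 11 at C1
Conditions: TsNHNH2, PPTS (cat.), EtOH, 50 °C
Reagents that add atoms: p-toluenesulfonohydrazide NNS(=O)(=O)c1ccc(C)cc1
Why: Tosylhydrazone formation at the only carbonyl group under a mild acidic buffer should avoid retro-aldol cleavage and dehydration of the tertiary β-hydroxy group; no stereocentre changes.

Step 7
Reactants: 12 tosylhydrazone of 11
Product: 15 (2R,4aS,7R,8aS)-2,4a-dimethyl-7-(prop-1-en-2-yl)decahydronaphthalen-2-ol, via N-boryl tosylhydrazine 13 (not isolated), via alkyl diazene 14 (not isolated)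
Conditions: catecholborane, CHCl3, 0 °C to rt; NaOAc·3H2O, reflux
Reagents that add atoms: none
Why: Caglioti-type tosylhydrazone reduction in the catecholborane (Kabalka) variant: hydride adds to C=N, acetate triggers loss of sulfinate and the diazene loses N2, removing the temporary C1 carbonyl without strong base; the transient C1 centre ends as CH2 and the isopropenyl group is not hydroborated at this temperature.

Step 8
Reactants: 16 2-bromo-4-chloro-1-iodobenzene; 17 1,3,5-trimethoxybenzene
Product: 19 (2-bromo-4-chlorophenyl)(2,4,6-trimethoxyphenyl)iodonium 4-methylbenzenesulfonate, via hydroxy(tosyloxy)iodoarene 18 (not isolated)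
Conditions: mCPBA, TsOH·H2O, MeCN, 55 °C; then 17, rt
Reagents that add atoms: p-toluenesulfonic acid Cc1ccc(cc1)S(O)(=O)=O
Why: One-pot synthesis of an aryl(trimethoxyphenyl)iodonium salt: the aryl iodide is oxidised to a Koser-type trivalent iodine tosylate, which undergoes electrophilic aromatic substitution with the electron-rich trimethoxybenzene.

Step 9
Reactants: 15 (2R,4aS,7R,8aS)-2,4a-dimethyl-7-(prop-1-en-2-yl)decahydronaphthalen-2-ol; 19 the iodonium tosylate
Product: 21 2-bromo-4-chloro-1-{[(2R,4aS,7R,8aS)-2,4a-dimethyl-7-(prop-1-en-2-yl)decahydronaphthalen-2-yl]oxy}benzene, via sodium alkoxide 20 (not isolated)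
Conditions: NaH, THF/toluene, 0 °C to rt; then 19, rt
Reagents that add atoms: none
Why: Metal-free O-arylation of a tertiary alkoxide with a diaryliodonium salt: ligand coupling on iodine should transfer the electron-poorer, ortho-substituted 2-bromo-4-chlorophenyl group and leave the trimethoxyphenyl group on iodine; the C3–O bond is not broken, so C3 keeps its configuration.

Step 10
Reactants: 21 the 2-bromo-4-chlorophenyl ether
Product: 23 2-[(2R,4aS,7R,8aS)-7-(2-bromo-4-chlorophenoxy)-4a,7-dimethyldecahydronaphthalen-2-yl]propan-2-ol, via tertiary hydroperoxide 22 (not isolated)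
Conditions: Mn(dpm)3 (cat.), PhSiH3, O2 (1 atm), i-PrOH/CH2Cl2, 0 °C to rt
Reagents that add atoms: dioxygen O=O
Why: Mukaiyama hydration: hydrogen-atom transfer from a manganese hydride to the 1,1-disubstituted alkene gives the tertiary radical, which is trapped by O2 and reduced to the Markovnikov alcohol; aryl halides and the ether are inert and no stereocentre is formed.

Step 11
Reactants: 24 2-allyl-4-bromophenol
Product: 25 2-(prop-2-en-1-yl)-4-(4,4,5,5-tetramethyl-1,3,2-dioxaborolan-2-yl)phenol
Conditions: B2pin2, Pd(dppf)Cl2 (cat.), KOAc, 1,4-dioxane, 85 °C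
Reagents that add atoms: bis(pinacolato)diboron CC1(C)OB(OC1(C)C)B1OC(C)(C)C(C)(C)O1
Why: Miyaura borylation of the aryl bromide, which tolerates the free phenol and the allyl group.

Step 12
Reactants: 23 the bromo chloro ether alcohol; 25 the phenol boronate
Product: 26 2-[(2R,4aS,7R,8aS)-7-{[5-chloro-4'-hydroxy-3'-(prop-2-en-1-yl)[1,1'-biphenyl]-2-yl]oxy}-4a,7-dimethyldecahydronaphthalen-2-yl]propan-2-ol
Conditions: Pd(dppf)Cl2 (cat.), K2CO3, 1,4-dioxane/H2O, 85 °C
Reagents that add atoms: none
Why: Suzuki–Miyaura coupling at the C–Br bond, which should undergo oxidative addition far faster than C–Cl with this catalyst, builds the biaryl in the presence of the free phenol and tertiary alcohol.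

Step 13
Reactants: 26 the biaryl chloride
Product: 27 2-[(2R,4aS,7R,8aS)-7-{[4'-hydroxy-3',5-di(prop-2-en-1-yl)[1,1'-biphenyl]-2-yl]oxy}-4a,7-dimethyldecahydronaphthalen-2-yl]propan-2-ol (target)
Conditions: allylBpin, Pd(OAc)2 (cat.), XPhos, K3PO4, THF/H2O, 60 °C
Reagents that add atoms: allylboronic acid pinacol ester C=CCB1OC(C)(C)C(C)(C)O1
Why: Suzuki–Miyaura allylation of the aryl chloride with a bulky biarylphosphine ligand that activates C–Cl at moderate temperature completes the target; no stereocentre is affected.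

**Compound list**
1 | (R)-(+)-limonene, (4R)-1-methyl-4-(prop-1-en-2-yl)cyclohex-1-ene | CC1=CC[C@@H](CC1)C(C)=C | starting material
2 | (3R)-6-hydroperoxy-6-methoxy-3-(prop-1-en-2-yl)heptanal (C6 epimers) | O=CC[C@H](C(C)=C)CCC(C)(OC)OO | intermediate
3 | (5R)-2-hydroperoxy-2,7,7-trimethoxy-5-(prop-1-en-2-yl)heptane (C2 epimers) | COC(OC)C[C@H](C(C)=C)CCC(C)(OC)OO | intermediate
4 | (5R)-7,7-dimethoxy-5-(prop-1-en-2-yl)heptan-2-one | COC(OC)C[C@H](C(C)=C)CCC(C)=O | intermediate
5 | (5R)-7,7-dimethoxy-2-methyl-5-(prop-1-en-2-yl)heptanenitrile (C2 epimers) | COC(OC)C[C@H](C(C)=C)CCC(C)C#N | intermediate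
6 | N-lithio ketimine of 7 | COC(OC)C[C@H](C(C)=C)CCC(C)C(C)=N[Li] | intermediate
7 | (6R)-8,8-dimethoxy-3-methyl-6-(prop-1-en-2-yl)octan-2-one (C3 epimers) | COC(OC)C[C@H](C(C)=C)CCC(C)C(C)=O | intermediate
8 | (3R)-6-methyl-7-oxo-3-(prop-1-en-2-yl)octanal (C6 epimers) | O=CC[C@H](C(C)=C)CCC(C)C(C)=O | intermediate
9 | (3E,6R)-9-methyl-6-(prop-1-en-2-yl)undec-3-ene-2,10-dione (C9 epimers) | CC(=O)/C=C/C[C@H](C(C)=C)CCC(C)C(C)=O | intermediate
10 | 1-[(1S,2R,5R)-2-acetyl-2-methyl-5-(prop-1-en-2-yl)cyclohexyl]propan-2-one (acetyl and 2-oxopropyl trans, 2-oxopropyl and isopropenyl cis) | CC(=O)[C@]1(C)CC[C@@H](C(C)=C)C[C@H]1CC(C)=O | intermediate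
11 | (3S,4aS,6R,8aR)-3-hydroxy-3,8a-dimethyl-6-(prop-1-en-2-yl)octahydronaphthalen-1(2H)-one (trans-fused, OH axial) | O[C@]1(C)CC(=O)[C@]2(C)CC[C@@H](C(C)=C)C[C@H]2C1 | intermediate
12 | N'-[(3S,4aS,6R,8aR)-3-hydroxy-3,8a-dimethyl-6-(prop-1-en-2-yl)octahydronaphthalen-1(2H)-ylidene]-4-methylbenzenesulfonohydrazide | O[C@]1(C)CC(=NNS(=O)(=O)c3ccc(C)cc3)[C@]2(C)CC[C@@H](C(C)=C)C[C@H]2C1 | intermediate
13 | N-(1,3,2-benzodioxaborol-2-yl) tosylhydrazine from 12 (C1 epimers) | O[C@]1(C)CC(N(NS(=O)(=O)c3ccc(C)cc3)B3Oc4ccccc4O3)[C@]2(C)CC[C@@H](C(C)=C)C[C@H]2C1 | intermediate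
14 | C1 diazene of the decalinol (C1 epimers) | O[C@]1(C)CC(N=N)[C@]2(C)CC[C@@H](C(C)=C)C[C@H]2C1 | intermediate
15 | (2R,4aS,7R,8aS)-2,4a-dimethyl-7-(prop-1-en-2-yl)decahydronaphthalen-2-ol | O[C@]1(C)CC[C@]2(C)CC[C@@H](C(C)=C)C[C@H]2C1 | intermediate
16 | 2-bromo-4-chloro-1-iodobenzene | Clc1ccc(I)c(Br)c1 | starting material
17 | 1,3,5-trimethoxybenzene | COc1cc(OC)cc(OC)c1 | starting material
18 | 2-bromo-4-chloro-1-[hydroxy(tosyloxy)iodo]benzene | Cc1ccc(cc1)S(=O)(=O)OI(O)c1ccc(Cl)cc1Br | intermediate
19 | (2-bromo-4-chlorophenyl)(2,4,6-trimethoxyphenyl)iodonium 4-methylbenzenesulfonate | COc1cc(OC)c([I+]c2ccc(Cl)cc2Br)c(OC)c1.Cc1ccc(cc1)S(=O)(=O)[O-] | intermediate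
20 | sodium (2R,4aS,7R,8aS)-2,4a-dimethyl-7-(prop-1-en-2-yl)decahydronaphthalen-2-olate | [Na+].[O-][C@]1(C)CC[C@]2(C)CC[C@@H](C(C)=C)C[C@H]2C1 | intermediate
21 | 2-bromo-4-chloro-1-{[(2R,4aS,7R,8aS)-2,4a-dimethyl-7-(prop-1-en-2-yl)decahydronaphthalen-2-yl]oxy}benzene | Clc1ccc(O[C@]2(C)CC[C@]3(C)CC[C@@H](C(C)=C)C[C@H]3C2)c(Br)c1 | intermediate
22 | 2-bromo-4-chloro-1-{[(2R,4aS,7R,8aS)-7-(2-hydroperoxypropan-2-yl)-2,4a-dimethyldecahydronaphthalen-2-yl]oxy}benzene | Clc1ccc(O[C@]2(C)CC[C@]3(C)CC[C@@H](C(C)(C)OO)C[C@H]3C2)c(Br)c1 | intermediate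
23 | 2-[(2R,4aS,7R,8aS)-7-(2-bromo-4-chlorophenoxy)-4a,7-dimethyldecahydronaphthalen-2-yl]propan-2-ol | Clc1ccc(O[C@]2(C)CC[C@]3(C)CC[C@@H](C(C)(C)O)C[C@H]3C2)c(Br)c1 | intermediate
24 | 2-allyl-4-bromophenol | C=CCc1cc(Br)ccc1O | starting material
25 | 2-(prop-2-en-1-yl)-4-(4,4,5,5-tetramethyl-1,3,2-dioxaborolan-2-yl)phenol | C=CCc1cc(ccc1O)B1OC(C)(C)C(C)(C)O1 | intermediate
26 | 2-[(2R,4aS,7R,8aS)-7-{[5-chloro-4'-hydroxy-3'-(prop-2-en-1-yl)[1,1'-biphenyl]-2-yl]oxy}-4a,7-dimethyldecahydronaphthalen-2-yl]propan-2-ol | Clc1ccc(O[C@]2(C)CC[C@]3(C)CC[C@@H](C(C)(C)O)C[C@H]3C2)c(-c2ccc(O)c(CC=C)c2)c1 | intermediate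
27 | 2-[(2R,4aS,7R,8aS)-7-{[4'-hydroxy-3',5-di(prop-2-en-1-yl)[1,1'-biphenyl]-2-yl]oxy}-4a,7-dimethyldecahydronaphthalen-2-yl]propan-2-ol | C=CCc1ccc(O[C@]2(C)CC[C@]3(C)CC[C@@H](C(C)(C)O)C[C@H]3C2)c(-c2ccc(O)c(CC=C)c2)c1 | target

**Totals**
Total step count: 13. Longest linear sequence: 11 (steps 1–7, 9, 10, 12, 13); steps 8 and 11 are side branches.

**Steps most likely to fail**

Step 5. What may go wrong: poor facial selectivity at C10 in the ring-B Michael closure (cis-fused material) or at C3 in the aldol closure, aldol closure in the other direction, or dehydration of the ketol. Fallback (sets out from 1, comes back at 15): epoxidation of 1 with mCPBA gives limonene 1,2-oxide F1, and ZnBr2-promoted Meinwald rearrangement gives dihydrocarvone F2. Condensation with (R)-1-phenylethylamine gives the imine F3, whose secondary enamine tautomer adds to methyl vinyl ketone on the face fixed by the auxiliary to give the Michael adduct imine F4. Aqueous acetic acid hydrolyses it to the diketone F5, and NaOMe in MeOH closes the octalone F6 (imine-directed Robinson annulation). Li/NH3 reduction gives the trans-fused decalone F7, and MeTi(OiPr)3, which should add from the equatorial side, gives 15.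

Step 9. What may go wrong: ortho-deprotonation of the iodonium salt to an aryne (regioisomeric ethers) or attack at iodine without ligand coupling (recovered alcohol). Fallback (sets out from 15 as its sodium alkoxide 20, comes back at 21): nucleophilic aromatic substitution of 20 on 2-bromo-1-fluoro-4-nitrobenzene in THF/DMF gives the nitroaryl ether F8; Fe/NH4Cl in aqueous ethanol reduces it to the aniline F9; t-BuONO and CuCl2 in MeCN convert this through the arenediazonium chloride F10 into 21 (aprotic Sandmeyer chlorination).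

Step 6. What may go wrong: slow condensation at the carbonyl flanked by the quaternary C10, with acid-promoted dehydration or retro-aldol cleavage of the β-hydroxy ketone taking over (the same sensitivity carries into step 7). Fallback (sets out from 11, comes back at 15): N-(trimethylsilyl)imidazole silylates the tertiary alcohol to the silyl ether ketone F11; LiAlH4 reduces the ketone to the secondary alcohol F12; NaH, CS2 and MeI give the xanthate F13; Bu3SnH with AIBN in hot toluene removes the C1 oxygen (Barton–McCombie deoxygenation) to give the silyl ether F14; Bu4NF in THF returns 15.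

**Further compounds**
F1 | step 5 | (4R)-limonene 1,2-oxide (epoxide epimers) | CC12OC1C[C@@H](CC2)C(C)=C
F2 | step 5 | (5R)-2-methyl-5-(prop-1-en-2-yl)cyclohexan-1-one, dihydrocarvone (C2 epimers) | CC1CC[C@H](CC1=O)C(C)=C
F3 | step 5 | imine of F2 with (R)-1-phenylethylamine | C[C@H](c1ccccc1)N=C1C[C@@H](CCC1C)C(C)=C
F4 | step 5 | Michael adduct imine, (R)-1-phenylethyl imine of F5 | C[C@H](c1ccccc1)N=C1C[C@@H](CC[C@@]1(C)CCC(C)=O)C(C)=C
F5 | step 5 | (2S,5R)-2-methyl-2-(3-oxobutyl)-5-(prop-1-en-2-yl)cyclohexan-1-one | CC(=O)CC[C@]1(C)CC[C@H](CC1=O)C(C)=C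
F6 | step 5 | (4aS,7R)-4a-methyl-7-(prop-1-en-2-yl)-4,4a,5,6,7,8-hexahydronaphthalen-2(3H)-one | O=C1CC[C@]2(C)CC[C@@H](C(C)=C)CC2=C1
F7 | step 5 | (4aS,7R,8aS)-4a-methyl-7-(prop-1-en-2-yl)octahydronaphthalen-2(1H)-one | O=C1CC[C@]2(C)CC[C@@H](C(C)=C)C[C@H]2C1
F8 | step 9 | 2-bromo-1-{[(2R,4aS,7R,8aS)-2,4a-dimethyl-7-(prop-1-en-2-yl)decahydronaphthalen-2-yl]oxy}-4-nitrobenzene | [O-][N+](=O)c1ccc(O[C@]2(C)CC[C@]3(C)CC[C@@H](C(C)=C)C[C@H]3C2)c(Br)c1
F9 | step 9 | 3-bromo-4-{[(2R,4aS,7R,8aS)-2,4a-dimethyl-7-(prop-1-en-2-yl)decahydronaphthalen-2-yl]oxy}aniline | Nc1ccc(O[C@]2(C)CC[C@]3(C)CC[C@@H](C(C)=C)C[C@H]3C2)c(Br)c1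
F10 | step 9 | arenediazonium chloride of F9 | [Cl-].N#[N+]c1ccc(O[C@]2(C)CC[C@]3(C)CC[C@@H](C(C)=C)C[C@H]3C2)c(Br)c1
F11 | step 6 | trimethylsilyl ether of ketol 11 | C[Si](C)(C)O[C@]1(C)CC(=O)[C@]2(C)CC[C@@H](C(C)=C)C[C@H]2C1
F12 | step 6 | C1 alcohol of F11 (C1 epimers) | C[Si](C)(C)O[C@]1(C)CC(O)[C@]2(C)CC[C@@H](C(C)=C)C[C@H]2C1
F13 | step 6 | S-methyl xanthate of F12 | C[Si](C)(C)O[C@]1(C)CC(OC(=S)SC)[C@]2(C)CC[C@@H](C(C)=C)C[C@H]2C1
F14 | step 6 | trimethylsilyl ether of 15 | C[Si](C)(C)O[C@]1(C)CC[C@]2(C)CC[C@@H](C(C)=C)C[C@H]2C1
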